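The strategy rests on reading the chain C2–C1–O–C1′–C2′ as a cis-2,5-diaryltetrahydrofuran. C1/C1′ are the benzylic ether carbons on coumarin C8/C8′ (unlike R/S descriptors) and C2/C2′ are the carbinols. Ring O1 is the ether oxygen, ring C2/C5 are C1/C1′, ring C3/C4 are C2/C2′, and the ring C3–C4 bond is cut afterwards. The key step attaches two coumarin-8-ylzinc units to both acetal carbons of an acetonide-fused 2,5-dimethoxytetrahydrofuran, a masked meso-tartaraldehyde, in one flask. It makes C8–C1, C8′–C1′ and both benzylic stereocentres, with the crowded ether oxygen already in place. Ring scission gives a meso dialdehyde, and a ligand-controlled double isopropenylation sets C2 and C2′ (both R), breaking the symmetry.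

Key step: step 6

**Remarks on the chemistry**
- Configuration: the target is 1R,2R,1′S,2′R. The two halves are diastereomeric (syn at C1/C2, anti at C1′/C2′). Substrate control therefore cannot serve both ends, and reagent control on a meso dialdehyde is required.
- Assumption: the antipode of the oxazoline–sulfonamide ligand in step 9 is defined by its outcome, which is Re-face delivery to RCHO. It is assigned beforehand on a simple α-alkoxy aldehyde. Both antipodes are made from (S)- or (R)-valinol.
- Leaving group: methoxy is a poor leaving group towards an arylzinc. It is exchanged for bromide in the same flask, so no strong external Lewis acid meets the zinc reagent or the ketal.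
- Acetal configuration: the commercial dihydrofuran is a cis/trans mixture. This does not matter, because the acetal carbons equilibrate during ketalisation and become planar in the key step.
- Dialdehyde handling: the glycol is cleaved with a supported reagent in CH2Cl2, and Cp2ZrCl2 rather than a silyl chloride turns over chromium. Both choices protect the enolisable, hydrate-prone dialdehyde.

**Step 1**
Reactants: 1 umbelliferone (7-hydroxycoumarin)
Product: 2 7-hydroxy-8-iodocoumarin
Conditions: I2 (1.0 equiv), KI, aq NH3, rt; then dilute H2SO4 to pH 2–3
Reagents that add atoms: iodine, II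
Why: This is an electrophilic aromatic iodination of the phenoxide, in which C8 (ortho to O7, the site that also reacts in Mannich, Duff and Claisen chemistry of umbelliferone) is the most nucleophilic carbon, one equivalent of iodine limits over-iodination, and any opened lactone re-closes on acidification.

**Step 2**
Reactants: 2 7-hydroxy-8-iodocoumarin
Product: 3 8-iodo-7-methoxycoumarin
Conditions: MeI, K2CO3, acetone, reflux
Reagents that add atoms: iodomethane, CI
Why: This is a Williamson ether synthesis (SN2 of the phenoxide on MeI), and the weak base leaves the lactone and the C–I bond untouched.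

**Step 3**
Reactants: 3 8-iodo-7-methoxycoumarin
Product: 4 (7-methoxy-2-oxochromen-8-yl)zinc iodide, LiCl-solvated, kept as a titrated stock solution
Conditions: Zn dust (activated with BrCH2CH2Br/TMSCl), LiCl, THF, 25–50 °C; cannula-filtered from excess Zn; THF largely exchanged for toluene
Reagents that add atoms: zinc, [Zn]
Why: This is a LiCl-assisted direct insertion of zinc into an aryl iodide, helped by the two ortho oxygen atoms, and the resulting C–Zn bond is too unreactive to attack the lactone or the enoate of a second molecule.

**Step 4**
Reactants: 5 2,5-dimethoxy-2,5-dihydrofuran (commercial cis/trans mixture)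
Product: 6 2,5-dimethoxytetrahydrofuran-3,4-diol (cis-3,4-diol, mixture at the two acetal carbons)
Conditions: OsO4 (cat.), NMO, acetone/H2O, rt; Na2SO3
Reagents that add atoms: N-methylmorpholine N-oxide, C[N+]1([O-])CCOCC1 (oxygen relayed by OsO4); water, O
Why: This is an Upjohn dihydroxylation, in which suprafacial [3+2] addition of OsO4 gives the cis-diol (anti to both methoxy groups in the cis isomer of 5) under neutral conditions that leave the acetals alone.

**Step 5**
Reactants: 6 2,5-dimethoxytetrahydrofuran-3,4-diol
Product: 7 meso 2,5-dimethoxytetrahydrofuran-3,4-diol acetonide (both OMe exo, trans to the dioxolane)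
Conditions: 2,2-dimethoxypropane, acetone, p-TsOH (cat.), rt; Et3N quench
Reagents that add atoms: 2,2-dimethoxypropane, COC(C)(C)OC
Why: This is an acid-catalysed transketalisation of a cis-1,2-diol, in which the acid and the liberated methanol also let the acetal carbons anomerise, so the mixture should drain towards the exo,exo meso isomer as it does for methyl 2,3-O-isopropylidene furanosides.

**Step 6**
Reactants: 7 meso 2,5-dimethoxytetrahydrofuran-3,4-diol acetonide; 4 (7-methoxy-2-oxochromen-8-yl)zinc iodide (3 equiv)
Product: 10 meso cis-2,5-bis(7-methoxy-2-oxochromen-8-yl)tetrahydrofuran-3,4-diol acetonide (both aryl groups trans to the dioxolane), via bis(furanosyl bromide) 8 (not isolated), via monoaryl furanosyl bromide 9 (not isolated)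
Conditions: (i) TMSBr (2.2 equiv), 4 Å MS, CH2Cl2, −20 °C → rt, volatiles off at 0 °C; (ii) 4, toluene/THF, −20 °C → rt; aq NH4Cl
Reagents that add atoms: bromotrimethylsilane, C[Si](C)(C)Br (its bromine is found only in 8 and 9, not in 10)
Why: Bromotrimethylsilane first swaps each exocyclic methoxy group for bromide (Me3SiOMe leaves for good, whereas any opening of the dioxolane or at the ring oxygen stays tethered and re-closes); the Lewis-acidic zinc(II) of 4 then abstracts bromide from one terminus at a time, and the dioxolane-fused five-membered oxocarbenium ion collapses with the aryl group of the zincate counter-ion, 8 → 9 → 10. The closest known reaction type is the transition-metal-free C-arylation of glycosyl and furanosyl halides (α-halo ethers in general) with arylzinc reagents, here run at both ends of one dialdose derivative. No ring is closed; the two bonds formed are C8–C1 and C8′–C1′. C1 is controlled by the cis-fused bicyclo[3.3.0] shape of the cation, whose concave face is roofed by the endo methyl of the isopropylidene unit, so the doubly ortho-substituted aryl should enter on the convex face, trans to the neighbouring C–O bond; C1′ is controlled in the same way in the cation from 9, which puts both aryl groups on one face (cis-2,5, unlike descriptors) and restores the mirror plane. The step needs exo attack twice, ionisation of the exocyclic leaving groups in preference to the ketal, and substitution faster than loss of H-3/H-4 (the entry to furans); the bicyclic shape, the irreversible departure of Me3SiOMe and the non-basic, halophilic zinc reagent (freed of zinc dust, which would cause Fischer–Zach-type reductive elimination) answer these in turn. The exo,exo isomer is also the least crowded one, so any acid-induced equilibration at these benzylic ether carbons should act in the same direction.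

**Step 7**
Reactants: 10 meso cis-2,5-bis(7-methoxy-2-oxochromen-8-yl)tetrahydrofuran-3,4-diol acetonide
Product: 11 meso cis-2,5-bis(7-methoxy-2-oxochromen-8-yl)tetrahydrofuran-3,4-diol (cis-diol, trans to both aryl groups)
Conditions: TFA/H2O (4:1), 0 °C → rt; toluene co-evaporation
Reagents that add atoms: none
Why: This is an acid-catalysed ketal hydrolysis, in which the isopropylidene ketal ionises through a tertiary oxocarbenium ion far more easily than the ring C–O bonds (their benzylic cations are destabilised by the adjacent C–O bond and the electron-poor pyranone), so C1/C1′ should keep their configuration and the lactones are acid-stable.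

**Step 8**
Reactants: 11 meso cis-2,5-bis(7-methoxy-2-oxochromen-8-yl)tetrahydrofuran-3,4-diol
Product: 12 meso 2,2′-oxybis[2-(7-methoxy-2-oxochromen-8-yl)acetaldehyde] (R,S at the two benzylic carbons)
Conditions: NaIO4 on silica gel, CH2Cl2, rt; filter, MgSO4, toluene azeotrope; used crude at once
Reagents that add atoms: none
Why: This is a Malaprade glycol cleavage through the cyclic periodate ester, fast for a cis-diol on a five-membered ring, which cuts only ring C3–C4, does not touch C1/C1′, and keeps the medium neutral and nearly water-free so that enolisation and cyclic hydrate formation are held back.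

**Step 9**
Reactants: 12 meso dialdehyde; 13 2-bromopropene (4 equiv)
Product: 14 target, (1R,2R,1′S,2′R)-bis[2-hydroxy-1-(7-methoxy-2-oxochromen-8-yl)-3-methylbut-3-en-1-yl] ether
Conditions: pre-formed Cr(III)·(valinol-derived oxazoline–sulfonamide) complex (20 mol %), NiCl2·neocuproine (4 mol %), Mn, Cp2ZrCl2, LiCl, MeCN, rt; aq Rochelle salt
Reagents that add atoms: none
Why: This is a catalytic asymmetric Nozaki–Hiyama–Kishi alkenylation, in which nickel activates the C–Br bond and the chiral chromium complex delivers the isopropenyl group to the Re face of each enantiotopic formyl group, so reagent control (working with the Felkin–Anh bias at the anti half and against it at the syn half) sets C2 and C2′ both as R, breaks the mirror symmetry and turns single errors into separable diastereomers, while the neutral, amine-free medium spares the C1–H bonds and the lactones.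

**Compound list**
1 | umbelliferone (7-hydroxy-2H-chromen-2-one) | O=c1ccc2ccc(O)cc2o1 | starting material
2 | 7-hydroxy-8-iodo-2H-chromen-2-one | O=c1ccc2ccc(O)c(I)c2o1 | intermediate
3 | 8-iodo-7-methoxy-2H-chromen-2-one | COc1ccc2ccc(=O)oc2c1I | intermediate
4 | (7-methoxy-2-oxo-2H-chromen-8-yl)zinc iodide (LiCl-solvated solution) | COc1ccc2ccc(=O)oc2c1[Zn]I | intermediate
5 | 2,5-dimethoxy-2,5-dihydrofuran (cis/trans mixture) | COC1C=CC(OC)O1 | starting material
6 | 2,5-dimethoxytetrahydrofuran-3,4-diol (cis-diol, acetal carbons mixed) | COC1OC(OC)[C@@H](O)[C@H]1O | intermediate
7 | meso 2,5-dimethoxytetrahydrofuran-3,4-diol acetonide (OMe groups exo) | CO[C@@H]1O[C@H](OC)[C@H]2OC(C)(C)O[C@@H]12 | intermediate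
8 | 2,5-dibromotetrahydrofuran-3,4-diol acetonide (C–Br centres labile) | BrC1OC(Br)[C@H]2OC(C)(C)O[C@@H]12 | intermediate (not isolated)
9 | 5-bromo-2-(7-methoxy-2-oxochromen-8-yl)tetrahydrofuran-3,4-diol acetonide (racemic, aryl exo, C–Br labile) | COc1ccc2ccc(=O)oc2c1[C@@H]1OC(Br)[C@H]2OC(C)(C)O[C@@H]12 | intermediate (not isolated)
10 | meso cis-2,5-bis(7-methoxy-2-oxochromen-8-yl)tetrahydrofuran-3,4-diol acetonide | COc1ccc2ccc(=O)oc2c1[C@@H]1O[C@H](c2c(OC)ccc3ccc(=O)oc23)[C@H]2OC(C)(C)O[C@@H]12 | intermediate
11 | meso cis-2,5-bis(7-methoxy-2-oxochromen-8-yl)tetrahydrofuran-3,4-diol | COc1ccc2ccc(=O)oc2c1[C@@H]1O[C@H](c2c(OC)ccc3ccc(=O)oc23)[C@@H](O)[C@H]1O | intermediate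
12 | meso 2,2′-oxybis[2-(7-methoxy-2-oxochromen-8-yl)acetaldehyde] | O=C[C@H](c1c(OC)ccc2ccc(=O)oc12)O[C@H](c1c(OC)ccc2ccc(=O)oc12)C=O | intermediate
13 | 2-bromopropene | C=C(C)Br | starting material
14 | CNP0283712.1, (1R,2R,1′S,2′R) | C=C(C)[C@@H](O)[C@H](O[C@@H](c1c(OC)ccc2ccc(=O)oc12)[C@H](O)C(=C)C)c1c(OC)ccc2ccc(=O)oc12 | target

Total step count: 9. Longest linear sequence: 7 (steps 1, 2, 3, 6, 7, 8, 9).

**Steps most likely to fail**

1. **Step 6.**
   - What may go wrong: exo selectivity may erode at one or both cations, since small π-nucleophiles are known to enter acetonide-fused furanosyl cations from the concave side under stereoelectronic control. Aryl transfer from the hindered zinc reagent may be so slow that proton loss from ring C3/C4 and aromatisation take over. The ketal may ionise in competition.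
   - Fallback: it sets out from 7 (converted into 8 as before) and comes back at 10. The polar substitution is replaced by a radical cross-coupling, namely the nickel-catalysed Negishi coupling of glycosyl bromides with ArZnI·LiCl (Ni(cod)2, 4,4′,4″-tri-tert-butylterpyridine, DMF/THF, rt).
   - Why it should help: each C–Br bond becomes an anomeric radical that nickel captures on the convex face, which is the established outcome for acetonide-fused furanosyl radicals. No cation is involved, so the E1 path is closed, and the tridentate ligand suppresses β-alkoxy elimination. The detour makes no compound outside the list (F0).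

2. **Step 9.**
   - What may go wrong: reagent control may be incomplete at the end that runs against the intrinsic aldehyde bias. C1/C1′ may epimerise through the enol during a slow coupling. The mono-adduct may rest as a metal hemiacetal that masks the second formyl group.
   - Fallback: it sets out from 12 and comes back at 14. An achiral Nozaki–Hiyama–Kishi reaction with 13 (CrCl2, cat. NiCl2, DMF) gives the bis(allylic alcohol) as a mixture at C2/C2′ F1. Dess–Martin oxidation erases these two centres and gives the meso bis(isopropenyl ketone) F2.
   - Stereocontrol: a double Corey–Bakshi–Shibata reduction with Me-CBS (in the antipode that leads to 14) and catecholborane at −78 °C installs both R carbinols. The bulky C1 substituent is taken as the large group, and catecholborane is chosen to avoid hydroboration of the 1,1-disubstituted alkenes.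

3. **Step 8.**
   - What may go wrong: the doubly activated benzylic α-carbons may epimerise on handling. The dialdehyde may be captured by water, which would stall the chromium addition.
   - Fallback: it sets out from 11 and comes back at 12. The cleavage is run deliberately in water (NaIO4, THF/H2O, 0 °C) so that the product is collected as its cyclic hydrate, cis-3,5-diaryl-1,4-dioxane-2,6-diol F3.
   - Why it should help: this hemiacetal form has no enolisable carbonyl, and it can be purified and stored. It is cracked to anhydrous 12 by azeotropic removal of water (toluene, 4 Å MS) immediately before step 9.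

**Further compounds**
F0 | step 6 | none | none
F1 | step 9 | bis[2-hydroxy-1-(7-methoxy-2-oxochromen-8-yl)-3-methylbut-3-en-1-yl] ether, R,S at C1/C1′, mixture at C2/C2′ | C=C(C)C(O)[C@H](O[C@@H](c1c(OC)ccc2ccc(=O)oc12)C(O)C(=C)C)c1c(OC)ccc2ccc(=O)oc12
F2 | step 9 | meso bis[1-(7-methoxy-2-oxochromen-8-yl)-3-methyl-2-oxobut-3-en-1-yl] ether | C=C(C)C(=O)[C@H](O[C@@H](c1c(OC)ccc2ccc(=O)oc12)C(=O)C(=C)C)c1c(OC)ccc2ccc(=O)oc12
F3 | step 8 | cis-3,5-bis(7-methoxy-2-oxochromen-8-yl)-1,4-dioxane-2,6-diol (hemiacetal carbons mixed) | OC1OC(O)[C@H](c2c(OC)ccc3ccc(=O)oc23)O[C@@H]1c1c(OC)ccc2ccc(=O)oc12
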